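## Structural features

Compound 26 (C26H36O4) is a 20-membered diaryl ether cyclophane. Benzene rings A and B are joined once through an ether oxygen (A1–O–B1) and once through an unbranched, saturated chain of fourteen methylenes running from B6 (C1) to A5 (C14). Ring A is 1,3,5-trisubstituted (A1 ether oxygen, A3 hydroxyl, A5 chain). Ring B is 1,2,4,6-tetrasubstituted (B1 ether oxygen, B2 and B4 hydroxyls, B6 chain), so the oxygen on B1 is flanked by two ortho substituents. There is no stereocentre and no stereogenic double bond, so no neighbouring stereocentres have to be related, and a ring of this size should not give separable atropisomers. The fragile part is the free hydroxyquinol-type ring B (B1 oxygen ortho to B2–OH and para to B4–OH), which is easily oxidised to quinones once unmasked; the diaryl ether and the chain are robust. The difficulty is threefold: the hindered A1–O–B1 bond is a poor candidate for phenol arylation, the all-meta pattern of ring A cannot be set by electrophilic substitution, and a 20-membered ring must be closed against oligomerisation. The key step uses the fact that the A1/A3/A5 pattern (aryloxy, hydroxyl, alkyl) is exactly what a vinylketene from a 3-alkylcyclobutenone gives with a terminal ynol ether. The B1 oxygen is therefore carried as an aryl ethynyl ether and ring A is grown onto it through new A2–A3 and A1–A6 bonds.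

## Logic of the disconnections

26 from 25. The last retrosynthetic move is not skeletal: restoring a C4=C5 double bond and two O-benzyl groups on B2 and B4 leads to 25. The reason is that the only operation on the finished macrocycle is then one hydrogenation, which erases the alkene geometry and frees the oxidation-prone ring B under hydrogen. The forward step must cleave two benzylic C–O bonds and saturate one alkene without touching the diaryl ether.

25 from 24. The C4=C5 double bond is cut to the two terminal alkenes of 24, a ring-closing metathesis in the forward sense. The cut lies in the flexible chain, away from both arenes, and it removes the macrocycle from the problem. The forward step needs high dilution and suppression of double-bond migration, because a shifted alkene would close to a ring one carbon smaller.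

24 from 14 and 19. Ring A is taken apart along A2–A3 and A1–A6, together with A3–A4, which in the forward direction is broken and re-formed. 14 brings A1, A2, the ether oxygen and the whole of ring B; 19 brings A3 to A6 and the long chain. The gain is a convergent union of two fragments of similar size in which the 1,3,5 pattern follows from the mechanism and the hindered O–B1 bond is already in place. The demand is that 14 captures the transient 20 faster than either partner decomposes at 80–110 °C, and that both terminal alkenes stay spectators.

14 from 11, and 11 from 8 and 9. The triple bond of 14 is traced back to the dichlorovinyl group of 11, and the O–C(sp2) bond of 11 is cut to 8 and 9. The reason is that the oxygen of 8, too hindered for arylation, should still add to the small electrophile 10 generated from 9. The forward steps need a base strong enough for elimination and halogen–metal exchange at a temperature low enough to spare the ring and benzylic C–H bonds.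

8 from 6, and 6 from 4. The B1–O bond of 8 is traced to the B1–CHO bond of 6 (aryl migration from carbon to oxygen), and the formyl group is then removed to give 4. Electrophilic formylation of 4 selects the ring carbon next to the chain and para to an oxygen, which is B1. The demand is regiocontrol in the formylation and an oxidant that leaves the terminal alkene alone.

4 from 1 and 2. The B6–C1 bond is cut between an aryl nucleophile (3, from 1) and a primary alkyl electrophile (2). Both pieces are simple, and the alkene of 2 is already the metathesis handle.

19 from 15 and 16. The bond between C14 and the four-membered ring is cut to an alkyl nucleophile (17, from 15) and 16, which acts as a cyclobutenone electrophilic at C3 after carbonyl addition and acid-induced transposition. The demand is 1,2-addition followed by clean hydrolysis without isomerising the strained enone.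

## Other disconnections considered

Alternative 1: The cut is the O–B1 bond, made as the ring-closing event. Constant-current anodic oxidation (carbon anode, LiClO4 in MeOH) of the symmetric hexabromide A2 would turn one tribromoresorcinol ring into a phenoxonium ion. A hydroxyl of the other ring would attack it at brominated B1, giving the macrocyclic bromo quinol ether A1. Zinc reduction and hydrogenolytic removal of the remaining bromines would then lead to 26.
- In its favour: A2 is symmetric and needs no protecting groups. Either ring may be oxidised and either hydroxyl of the nucleophilic ring may attack, and B1 and B5 are equivalent, so the only wrong site on the ring is B3. The hindered C–O bond and the macrocycle would arise in one operation.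
- Against it: a phenoxonium ion partitions under little control between B1 and B3, between intra- and intermolecular attack, and between the phenol and methanol as nucleophile. The dilution a 20-membered closure wants conflicts with the conductivity and current density an electrolysis needs. Six bromines must be installed and removed, and resorcinols are prone to over-oxidation.
- Comparison: on step count this plan is better than the chosen one, roughly half the length. It is equal in leaving no lasting stereochemistry, since the B1 centre of A1 is erased on reduction. The chosen plan is stronger in mechanism: the regiochemistry of ring A is fixed by alkyne polarisation in a pericyclic cascade, and ring closure is left to a separate, well-behaved metathesis.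

Alternative 2: The cuts are the A3–O and B4–O bonds, made last by C–H functionalisation. The deoxy macrocycle A4 would be borylated with B2pin2 and [Ir(OMe)(cod)]2/4,4'-di-tert-butyl-2,2'-bipyridine, and both C–B bonds oxidised in the same flask with KHSO5 to give A3. BBr3 would then free the B2 hydroxyl to give 26.
- In its favour: steric control is clear. On ring A only A3 has no ortho neighbour, and on ring B only B4 has none. The building blocks for A4 carry two oxygens fewer, so they are simpler and need fewer protecting groups; on this point the alternative is better.
- Against it: the hindered A1–O–B1 bond must still be made by arylation of a 2,6-disubstituted phenol, which is the problem the chosen plan avoids. A macrocyclisation is still required. Borylation must go to completion at two sites on a valuable late intermediate, with some risk at the position ortho to the small methoxy group, and a demethylation remains.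
- Comparison: regiochemical predictability is equal (steric control there, electronic control here). Step count is equal or slightly better for the alternative. The chosen plan has the advantage that its riskiest step joins two cheap fragments early, not a finished macrocycle late.

Alternative 3: The cut is the C5–C6 bond between sp carbons. Slow addition of the bis(terminal alkyne) A6 to Cu(OAc)2 in pyridine would couple the two alkyne termini oxidatively (Glaser–Eglinton) and close the 20-membered ring as the triyne A5. Exhaustive hydrogenation and BBr3 would give 26.
- In its favour: oxidative alkyne coupling under pseudo-dilution is a proven way to large rings. The product has no E/Z isomers and cannot suffer double-bond migration with ring contraction; on this point it is better than metathesis. The closure site is as remote from the arenes as in the chosen plan, an equal point.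
- Against it: four collinear sp carbons (C4–C7) plus the rigid A5–C14≡C13 unit leave few flexible atoms to span the ring, so strain and oligomerisation are concerns. All phenols must be masked, three triple bonds must be hydrogenated and three methyl ethers cleaved. The hindered diaryl ether again has to come from an arylation. Each alkyne needs its own installation, so the sequence would be clearly longer.
- Comparison: the chosen plan is shorter and more convergent, and it solves the ring A pattern and the hindered ether in one step; the alternative only solves the ring closure.

Key step: step 7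

Remarks on the chemistry (assumptions and checks):
- The two ring B oxygens are carried as benzyl ethers, so that one hydrogenation saturates C4=C5 and frees B2–OH and B4–OH; 1 is assumed to be purchasable.
- 25 is expected as an E/Z mixture at C4=C5, which is immaterial because step 9 saturates that bond; 26 has no stereocentre.
- Chain count: five carbons from 2 and eleven from 15, less two lost as ethylene in step 8, give the fourteen methylenes C1–C14.
- The transient [2+2] adduct 21 is numbered systematically as a 4-alkenylcyclobut-2-en-1-one, with the alkenyl group on the sp3 ring carbon next to the carbonyl.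
- An aryl aldehyde without a free ortho or para hydroxyl does not undergo the classical basic Dakin reaction, and a peracid would endanger the terminal alkene; step 3 therefore uses hydrogen peroxide under acid catalysis.

## Route

Step 1
Reactants: 1 1,3-bis(benzyloxy)-5-bromobenzene; 2 5-bromopent-1-ene
Product: 4 1,3-bis(benzyloxy)-5-(pent-4-en-1-yl)benzene, via aryl Grignard reagent 3 (not isolated)
Conditions: Mg, THF, reflux; then 2, Li2CuCl4 (3 mol%), THF, 0 °C → rt
Reagents that add atoms: none
Why: Kochi-type copper-catalysed cross-coupling of an aryl Grignard reagent with a primary alkyl bromide; the benzyl ethers are inert to magnesium insertion and the remote terminal alkene of 2 takes no part.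

Step 2
Reactants: 4 1,3-bis(benzyloxy)-5-(pent-4-en-1-yl)benzene
Product: 6 2,4-bis(benzyloxy)-6-(pent-4-en-1-yl)benzaldehyde, via iminium salt 5 (not isolated)
Conditions: POCl3, DMF, 0 → 70 °C; then H2O, 0 °C → rt
Reagents that add atoms: N,N-dimethylformamide CN(C)C=O; water O
Why: Vilsmeier–Haack formylation; the carbon para to one benzyloxy group and ortho to the other, next to the chain, is the most nucleophilic accessible site, while the carbon between the two benzyloxy groups is shielded on both sides, as is general for 5-alkylresorcinol diethers; water hydrolyses iminium salt 5.

Step 3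
Reactants: 6 2,4-bis(benzyloxy)-6-(pent-4-en-1-yl)benzaldehyde
Product: 8 2,4-bis(benzyloxy)-6-(pent-4-en-1-yl)phenol, via aryl formate 7 (not isolated)
Conditions: 30% H2O2, cat. H2SO4, MeOH, 0 °C → rt
Reagents that add atoms: hydrogen peroxide OO
Why: Acid-mediated Dakin oxidation (Baeyer–Villiger-type 1,2-aryl shift in the peroxy hemiacetal); the electron-rich aryl group migrates in preference to hydride, formate 7 is methanolysed in the same flask, and hydrogen peroxide without a peracid should leave the isolated terminal alkene untouched.

Step 4
Reactants: 8 2,4-bis(benzyloxy)-6-(pent-4-en-1-yl)phenol; 9 trichloroethylene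
Product: 11 1,5-bis(benzyloxy)-2-{[(E)-1,2-dichloroethenyl]oxy}-3-(pent-4-en-1-yl)benzene, via dichloroacetylene 10 (not isolated)
Conditions: K2CO3, DMF, 70 °C, under argon
Reagents that add atoms: none
Why: Base-mediated O-dichlorovinylation of a phenol with trichloroethylene, most plausibly by dehydrochlorination to 10 in solution and anti addition of the phenoxide, which fixes the E geometry; the hindered B1–O–C bond is thus made by addition to a slim sp carbon and not by arylation.

Step 5
Reactants: 11 1,5-bis(benzyloxy)-2-{[(E)-1,2-dichloroethenyl]oxy}-3-(pent-4-en-1-yl)benzene
Product: 14 1,5-bis(benzyloxy)-2-(ethynyloxy)-3-(pent-4-en-1-yl)benzene, via chloroethynyl ether 12 (not isolated), via lithium acetylide 13 (not isolated)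
Conditions: n-BuLi (2.3 equiv), THF, −78 → −40 °C; then H2O, −78 °C; quick filtration through basic Al2O3, used at once as a toluene solution
Reagents that add atoms: none
Why: Dehydrochlorination of the 1,2-dichlorovinyl ether to 12, chlorine–lithium exchange to 13 and protonation, the standard entry to terminal ynol ethers; at −78 °C elimination should outrun metalation of the ring or of the benzylic positions.

Step 6
Reactants: 15 11-bromoundec-1-ene; 16 3-ethoxycyclobut-2-en-1-one
Product: 19 3-(undec-10-en-1-yl)cyclobut-2-en-1-one, via alkenyl Grignard reagent 17 (not isolated), via tertiary cyclobutenol 18 (not isolated)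
Conditions: Mg, THF, rt; then 16, THF, −78 °C; then 1 M HCl, 0 °C → rt
Reagents that add atoms: water O
Why: 1,2-Addition of the Grignard reagent to the vinylogous ester carbonyl, then acid-induced enol ether hydrolysis and dehydration (Stork–Danheiser-type transposition) gives the 3-alkylcyclobutenone; enolisation does not compete because the enolate would be a cyclobutadiene.

Step 7
Reactants: 14 1,5-bis(benzyloxy)-2-(ethynyloxy)-3-(pent-4-en-1-yl)benzene; 19 3-(undec-10-en-1-yl)cyclobut-2-en-1-one
Product: 24 3-[2,4-bis(benzyloxy)-6-(pent-4-en-1-yl)phenoxy]-5-(undec-10-en-1-yl)phenol, via vinylketene 20 (not isolated), via 4-alkenylcyclobutenone 21 (not isolated), via dienylketene 22 (not isolated), via cyclohexa-2,4-dienone 23 (not isolated)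
Conditions: 19 (1.5 equiv), PhMe (0.4 M), argon, 80 → 110 °C; then KOH, MeOH, 60 °C; acidic work-up
Reagents that add atoms: none
Why: Danheiser benzannulation. Heating opens 19 reversibly by four-electron conrotatory electrocyclic cleavage of its C1–C4 bond to vinylketene 20. The polarised ynol ether 14 adds to the ketene C=C in a [2+2] cycloaddition: its unsubstituted nucleophilic carbon bonds to the ketene carbonyl carbon (new A2–A3 bond) and its oxygen-bearing carbon to the ketene α-carbon (new A1–A6 bond), giving 21. A second four-electron opening gives dienylketene 22; ring A then closes by thermally allowed six-electron disrotatory electrocyclisation, which re-forms the A3–A4 bond, and tautomerisation of 23 gives 24. The closest known reaction type is the benzannulation of 3-alkylcyclobutenones with alkoxy- and siloxyacetylenes, of which an aryloxyacetylene is a less electron-rich member. No stereocentre is created, since the sp3 carbon of 21 is lost on ring opening. The step needs regioselectivity in the [2+2] event, secured by donation from the ether oxygen of 14, which places OAr meta to OH and the chain meta to both. It also needs chemoselectivity for the alkyne over the two unactivated terminal alkenes, secured by the far higher ketenophilicity of an ynol ether. The hydroxide treatment only returns 24 from any aryl ester formed by acylation of 24 with 20.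

Step 8
Reactants: 24 3-[2,4-bis(benzyloxy)-6-(pent-4-en-1-yl)phenoxy]-5-(undec-10-en-1-yl)phenol
Product: 25 macrocyclic C4=C5 alkene (E/Z mixture): the 20-membered diaryl ether ring of 26 with a C4=C5 double bond, benzyl ethers on the B2 and B4 oxygens and a free A3 hydroxyl
Conditions: second-generation Grubbs catalyst (H2IMes)(PCy3)Cl2Ru=CHPh (10 mol%, two portions), 1,4-benzoquinone (20 mol%), CH2Cl2 (1 mM), 40 °C
Reagents that add atoms: none
Why: Ring-closing olefin metathesis of two monosubstituted alkenes at high dilution; the 20-membered ring is nearly strain-free, loss of ethylene drives closure, the free phenol is tolerated by the ruthenium carbene, and 1,4-benzoquinone suppresses hydride-mediated double-bond migration that would lead to ring-contracted homologues.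

Step 9
Reactants: 25 macrocyclic C4=C5 alkene (E/Z mixture)
Product: 26 CNP0173380.0
Conditions: H2 (1 atm), 10% Pd/C, EtOAc/MeOH, rt
Reagents that add atoms: none
Why: Heterogeneous hydrogenation saturates the disubstituted alkene, which makes the E/Z mixture converge, and hydrogenolyses both benzyl aryl ethers in the same operation; the diaryl ether and the arenes are inert, and the oxidation-sensitive ring B is unveiled under hydrogen.

## Compound list

1 | 1,3-bis(benzyloxy)-5-bromobenzene | Brc1cc(OCc2ccccc2)cc(OCc2ccccc2)c1 | starting material
2 | 5-bromopent-1-ene | C=CCCCBr | starting material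
3 | [3,5-bis(benzyloxy)phenyl]magnesium bromide | Br[Mg]c1cc(OCc2ccccc2)cc(OCc2ccccc2)c1 | intermediate
4 | 1,3-bis(benzyloxy)-5-(pent-4-en-1-yl)benzene | C=CCCCc1cc(OCc2ccccc2)cc(OCc2ccccc2)c1 | intermediate
5 | N-{[2,4-bis(benzyloxy)-6-(pent-4-en-1-yl)phenyl]methylidene}-N-methylmethanaminium chloride | C[N+](C)=Cc1c(CCCC=C)cc(OCc2ccccc2)cc1OCc1ccccc1.[Cl-] | intermediate
6 | 2,4-bis(benzyloxy)-6-(pent-4-en-1-yl)benzaldehyde | O=Cc1c(CCCC=C)cc(OCc2ccccc2)cc1OCc1ccccc1 | intermediate
7 | 2,4-bis(benzyloxy)-6-(pent-4-en-1-yl)phenyl formate | O=COc1c(CCCC=C)cc(OCc2ccccc2)cc1OCc1ccccc1 | intermediate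
8 | 2,4-bis(benzyloxy)-6-(pent-4-en-1-yl)phenol | Oc1c(CCCC=C)cc(OCc2ccccc2)cc1OCc1ccccc1 | intermediate
9 | trichloroethylene | ClC=C(Cl)Cl | starting material
10 | dichloroacetylene | ClC#CCl | intermediate
11 | 1,5-bis(benzyloxy)-2-{[(E)-1,2-dichloroethenyl]oxy}-3-(pent-4-en-1-yl)benzene | Cl/C=C(/Cl)Oc1c(CCCC=C)cc(OCc2ccccc2)cc1OCc1ccccc1 | intermediate
12 | 1,5-bis(benzyloxy)-2-[(chloroethynyl)oxy]-3-(pent-4-en-1-yl)benzene | ClC#COc1c(CCCC=C)cc(OCc2ccccc2)cc1OCc1ccccc1 | intermediate
13 | lithium [2,4-bis(benzyloxy)-6-(pent-4-en-1-yl)phenoxy]acetylide | [Li]C#COc1c(CCCC=C)cc(OCc2ccccc2)cc1OCc1ccccc1 | intermediate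
14 | 1,5-bis(benzyloxy)-2-(ethynyloxy)-3-(pent-4-en-1-yl)benzene | C#COc1c(CCCC=C)cc(OCc2ccccc2)cc1OCc1ccccc1 | intermediate
15 | 11-bromoundec-1-ene | C=CCCCCCCCCCBr | starting material
16 | 3-ethoxycyclobut-2-en-1-one | CCOC1=CC(=O)C1 | starting material
17 | undec-10-en-1-ylmagnesium bromide | C=CCCCCCCCCC[Mg]Br | intermediate
18 | 3-ethoxy-1-(undec-10-en-1-yl)cyclobut-2-en-1-ol | CCOC1=CC(O)(CCCCCCCCCC=C)C1 | intermediate
19 | 3-(undec-10-en-1-yl)cyclobut-2-en-1-one | O=C1C=C(CCCCCCCCCC=C)C1 | intermediate
20 | 3-methylidenetetradeca-1,13-dien-1-one (vinylketene) | O=C=CC(=C)CCCCCCCCCC=C | intermediate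
21 | 3-[2,4-bis(benzyloxy)-6-(pent-4-en-1-yl)phenoxy]-4-(trideca-1,12-dien-2-yl)cyclobut-2-en-1-one (racemic, transient) | O=C1C=C(Oc2c(CCCC=C)cc(OCc3ccccc3)cc2OCc2ccccc2)C1C(=C)CCCCCCCCCC=C | intermediate
22 | (3E)-3-[2,4-bis(benzyloxy)-6-(pent-4-en-1-yl)phenoxy]-5-methylidenehexadeca-1,3,15-trien-1-one (dienylketene) | O=C=C/C(Oc1c(CCCC=C)cc(OCc2ccccc2)cc1OCc1ccccc1)=C\C(=C)CCCCCCCCCC=C | intermediate
23 | 3-[2,4-bis(benzyloxy)-6-(pent-4-en-1-yl)phenoxy]-5-(undec-10-en-1-yl)cyclohexa-2,4-dien-1-one | O=C1C=C(Oc2c(CCCC=C)cc(OCc3ccccc3)cc2OCc2ccccc2)C=C(CCCCCCCCCC=C)C1 | intermediate
24 | 3-[2,4-bis(benzyloxy)-6-(pent-4-en-1-yl)phenoxy]-5-(undec-10-en-1-yl)phenol | C=CCCCCCCCCCc1cc(O)cc(Oc2c(OCc3ccccc3)cc(OCc3ccccc3)cc2CCCC=C)c1 | intermediate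
25 | B2,B4-di-O-benzyl-4,5-didehydro derivative of 26 (20-membered diaryl ether macrocycle with C4=C5 alkene, E/Z mixture, geometry left open) | Oc1cc2cc(c1)Oc1c(OCc3ccccc3)cc(OCc3ccccc3)cc1CCCC=CCCCCCCCCC2 | intermediate
26 | CNP0173380.0: 20-membered macrocycle in which a 3-hydroxyphenoxy ring A (A1 O, A3 OH) and a 2,4-dihydroxyphenyl ring B (B1 O, B2 OH, B4 OH) are linked by the A1–O–B1 ether and by a tetradecane-1,14-diyl chain from B6 to A5; no stereocentre | Oc1cc2cc(c1)Oc1c(O)cc(O)cc1CCCCCCCCCCCCCC2 | target

## Step count and risks

Total step count: 9. Longest linear sequence: 8 (steps 1, 2, 3, 4, 5, 7, 8, 9); the cyclobutenone branch contributes step 6.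

Least certain steps:

Step 7 (key step).
- Risk: capture of vinylketene 20 may be slow, because an aryloxy group donates less than an alkoxy group. Dimerisation or oligomerisation of the ketene, thermal polymerisation of the terminal ynol ether, and addition of the product phenol to unreacted ynol ether could then consume the partners before ring A forms.
- Mitigation within the step: 19 in excess, staged heating, exclusion of acid.
- Fallback (known chemistry, sets out from 8, returns at 26): the ether is made by arylation and ring A is brought in ready-made. Kumada–Corriu coupling of 17 with an excess of commercial 1-(benzyloxy)-3,5-dibromobenzene (PdCl2(dppf), THF) would give 1-(benzyloxy)-3-bromo-5-(undec-10-en-1-yl)benzene F1. Ullmann-type coupling of 8 with F1 (CuI, picolinic acid, K3PO4, DMSO, 90 °C, conditions suited to 2,6-disubstituted phenols) would give 1,5-bis(benzyloxy)-2-[3-(benzyloxy)-5-(undec-10-en-1-yl)phenoxy]-3-(pent-4-en-1-yl)benzene F2. Ring-closing metathesis as in step 8 would give the tri-O-benzyl macrocyclic alkene F3, and hydrogenation as in step 9 would deliver 26.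

Step 5.
- Risk: the excess of n-BuLi needed for chlorine–lithium exchange may cause competing metalation of the ring carbon between the two benzyloxy groups, or the exchange may stay incomplete. The terminal ynol ether cannot be purified at leisure, since it is prone to hydration and polymerisation on acidic supports.
- Fallback (sets out from 8, returns at 14): O-formylation of 8 (acetic formic anhydride, pyridine) would give 7. Ramirez-type dibromomethylenation of the formate carbonyl (CBr4, PPh3, Et3N, CH2Cl2) would give 1,5-bis(benzyloxy)-2-[(2,2-dibromoethenyl)oxy]-3-(pent-4-en-1-yl)benzene F4. Bromine–lithium exchange with n-BuLi at −78 °C and Fritsch–Buttenberg–Wiechell rearrangement would lead through 13 to 14 without any chloroalkyne stage and without the dichloroacetylene chemistry of step 4.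
- If 14 itself proves too labile to carry into step 7, the fallback given for step 7 applies.

Step 8.
- Risk: intermolecular metathesis to dimers and oligomers, and double-bond migration before closure. The latter would give ring-contracted homologues that can no longer be separated after hydrogenation.
- Fallback (sets out from 24, returns at 25): Lemieux–Johnson cleavage of both terminal alkenes (cat. OsO4, NaIO4, 2,6-lutidine, dioxane/H2O) would give the dialdehyde 4-{3,5-bis(benzyloxy)-2-[3-hydroxy-5-(10-oxodecyl)phenoxy]phenyl}butanal F5. Intramolecular McMurry coupling with low-valent titanium (TiCl3(DME)1.5, Zn–Cu couple, DME, reflux, syringe-pump addition, excess reagent to allow for the phenol) would join C4 and C5 and give 25; no metal hydride is present that could shift the new double bond.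

Step 3.
- Risk: over-oxidation of the product, a hydroquinone monoether-type phenol, to quinones by the peroxide; or stalling of the rearrangement at the dimethyl acetal of 6.
- Fallback (sets out from 4, returns at 8): bromination of 4 with NBS (MeCN, 0 °C) should go to the same ring carbon as the formylation and give 1,5-bis(benzyloxy)-2-bromo-3-(pent-4-en-1-yl)benzene F6. Bromine–lithium exchange (n-BuLi, THF, −78 °C) would give [2,4-bis(benzyloxy)-6-(pent-4-en-1-yl)phenyl]lithium F7. Trapping with B(OMe)3 would give dimethyl [2,4-bis(benzyloxy)-6-(pent-4-en-1-yl)phenyl]boronate F8, and oxidation with alkaline H2O2 at 0 °C, which does not epoxidise an isolated alkene, would give 8.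

Step 1.
- Risk: homocoupling of the aryl Grignard reagent, or slow alkylation of the arylcopper species by the unactivated primary bromide with net reduction of the arene.
- Fallback (sets out from 1 and 2, returns at 4): the polarity is reversed in a Negishi coupling. Zinc insertion into 2 (Zn dust, LiCl, THF) would give pent-4-en-1-ylzinc bromide F9, which would couple with 1 under Pd(OAc)2/SPhos in THF to give 4.

## Further compounds

F1 | step 7 | 1-(benzyloxy)-3-bromo-5-(undec-10-en-1-yl)benzene | C=CCCCCCCCCCc1cc(Br)cc(OCc2ccccc2)c1
F2 | step 7 | 1,5-bis(benzyloxy)-2-[3-(benzyloxy)-5-(undec-10-en-1-yl)phenoxy]-3-(pent-4-en-1-yl)benzene | C=CCCCCCCCCCc1cc(OCc2ccccc2)cc(Oc2c(OCc3ccccc3)cc(OCc3ccccc3)cc2CCCC=C)c1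
F3 | step 7 | A3,B2,B4-tri-O-benzyl-4,5-didehydro derivative of 26 (macrocyclic C4=C5 alkene, E/Z mixture) | C(Oc1cc2cc(c1)Oc1c(OCc3ccccc3)cc(OCc3ccccc3)cc1CCCC=CCCCCCCCCC2)c1ccccc1
F4 | step 5 | 1,5-bis(benzyloxy)-2-[(2,2-dibromoethenyl)oxy]-3-(pent-4-en-1-yl)benzene | BrC(Br)=COc1c(CCCC=C)cc(OCc2ccccc2)cc1OCc1ccccc1
F5 | step 8 | 4-{3,5-bis(benzyloxy)-2-[3-hydroxy-5-(10-oxodecyl)phenoxy]phenyl}butanal | O=CCCCCCCCCCc1cc(O)cc(Oc2c(OCc3ccccc3)cc(OCc3ccccc3)cc2CCCC=O)c1
F6 | step 3 | 1,5-bis(benzyloxy)-2-bromo-3-(pent-4-en-1-yl)benzene | Brc1c(CCCC=C)cc(OCc2ccccc2)cc1OCc1ccccc1
F7 | step 3 | [2,4-bis(benzyloxy)-6-(pent-4-en-1-yl)phenyl]lithium | [Li]c1c(CCCC=C)cc(OCc2ccccc2)cc1OCc1ccccc1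
F8 | step 3 | dimethyl [2,4-bis(benzyloxy)-6-(pent-4-en-1-yl)phenyl]boronate | COB(OC)c1c(CCCC=C)cc(OCc2ccccc2)cc1OCc1ccccc1
F9 | step 1 | pent-4-en-1-ylzinc bromide | C=CCCC[Zn]Br
A1 | alternative 1 | macrocyclic 4-aryloxy-4-bromo-3-hydroxycyclohexa-2,5-dienone (bromo quinol ether, racemic at B1) | Oc1c(Br)c2c(Br)c(c1Br)OC1(Br)C(O)=C(Br)C(=O)C(Br)=C1CCCCCCCCCCCCCC2
A2 | alternative 1 | 1,14-bis(2,4,6-tribromo-3,5-dihydroxyphenyl)tetradecane | Oc1c(Br)c(O)c(Br)c(CCCCCCCCCCCCCCc2c(Br)c(O)c(Br)c(O)c2Br)c1Br
A3 | alternative 2 | B2-O-methyl ether of 26 | COc1cc(O)cc2c1Oc1cc(O)cc(c1)CCCCCCCCCCCCCC2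
A4 | alternative 2 | deoxy macrocycle lacking the A3 and B4 hydroxyls (B2 methyl ether) | COc1cccc2c1Oc1cccc(c1)CCCCCCCCCCCCCC2
A5 | alternative 3 | macrocyclic triyne trimethyl ether (C4–C7 diyne and C13–C14 alkyne) | COc1cc2cc(c1)Oc1c(OC)cc(OC)cc1CCCC#CC#CCCCCCC#C2
A6 | alternative 3 | open-chain bis(terminal alkyne) trimethyl ether | COc1cc(C#CCCCCCC#C)cc(Oc2c(OC)cc(OC)cc2CCCC#C)c1
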